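**Retrosynthetic overview**
1. The target comes from global hydrogenolysis of a bis-stearate that carries a second, sacrificial stearate on the benzylic carbon of the C4 side chain. That bis-stearate comes, by acylation and LiAlH4 reduction, from a cis-fused 3,6-diaryl-furo[3,4-c]furan-1-one.
2. Enabling feature: the oxolane ring holds the unit C2(aryl)H–O1–C5H2, which is the carbonyl ylide of a vanillin ether and a methylene. C3 and C4 carry their CH2O and CH2Ar arms cis, so one oxygen can tie them into a γ-lactone (CH2O raised to C=O, ArCH2 raised to ArCH–O), and the C3–C4 bond becomes the C=C of a 5-aryl-butenolide.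
3. Key disconnection: [3+2] cycloaddition of ArCH=O(+)–CH2(−) to (S)-5-arylfuran-2(5H)-one makes C5–C4 and C3–C2 at once, with the O-bound CH2 acting as a carbanion (polarity reversal). The butenolide stereocentre steers all three new centres and is erased at the end.
4. Both partners come from O-benzylvanillin in two steps each. Ring order: lactone ring B (temporary) first, oxolane ring A in the key step, ring B opened afterwards.

Key step: step 5

Abbreviation: Ar = 4-(benzyloxy)-3-methoxyphenyl.
Assumption: (S,S)-ProPhenol is written as the ligand antipode that directs the alkynyl group to the Si face of the aldehyde; should the carbinol prove to be the S enantiomer (Mosher ester analysis), (R,R)-ProPhenol is taken instead and nothing else changes.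

Step 1
Reactants: 1 4-(benzyloxy)-3-methoxybenzaldehyde (O-benzylvanillin); 2 methyl propiolate
Product: 3 methyl (R)-4-[4-(benzyloxy)-3-methoxyphenyl]-4-hydroxybut-2-ynoate
Conditions: 2 (3 equiv), Me2Zn (3 equiv), (S,S)-ProPhenol (10 mol %), Ph3PO (20 mol %), toluene, 4 °C; aq NH4Cl
Reagents that add atoms: none
Why: Zinc–ProPhenol-catalysed asymmetric alkynylation of an aryl aldehyde, in which the dinuclear zinc alkynylide held in the chiral pocket should deliver the propiolate to the Si face and so set the carbinol centre (R by the CIP rules because the substituted alkynyl carbon outranks the aryl carbon).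

Step 2
Reactants: 3 methyl (R)-4-[4-(benzyloxy)-3-methoxyphenyl]-4-hydroxybut-2-ynoate
Product: 5 (5S)-5-[4-(benzyloxy)-3-methoxyphenyl]furan-2(5H)-one, via Z-hydroxy enoate 4 (not isolated)
Conditions: H2 (1 atm), Pd/CaCO3 poisoned with Pb(OAc)2 (Lindlar catalyst), quinoline, EtOAc, rt; then SiO2, CH2Cl2, rt
Reagents that add atoms: none
Why: Lindlar semihydrogenation (syn addition of H2) gives the Z-enoate, whose hydroxyl and ester lie side by side so that lactonisation follows, while the carbinol centre is untouched (the descriptor becomes S only because the alkenyl carbon ranks below the aryl carbon) and the aryl benzyl ether survives the poisoned catalyst.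

Step 3
Reactants: 1 4-(benzyloxy)-3-methoxybenzaldehyde; 6 (trimethylsilyl)methanol
Product: 7 1-(benzyloxy)-4-{bis[(trimethylsilyl)methoxy]methyl}-2-methoxybenzene (bis[(trimethylsilyl)methyl] acetal of 1)
Conditions: 6 (2.5 equiv), PPTS (cat.), cyclohexane, Dean–Stark, reflux; Et3N quench
Reagents that add atoms: none
Why: Acid-catalysed acetalisation driven by azeotropic removal of water, with a primary alcohol whose C–Si bond is inert to weak acid, and no stereocentre is formed.

Step 4
Reactants: 7 bis[(trimethylsilyl)methyl] acetal of 1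
Product: 8 ({[4-(benzyloxy)-3-methoxyphenyl](chloro)methoxy}methyl)trimethylsilane (racemic α-chloro ether, used crude)
Conditions: AcCl (1.05 equiv), CH2Cl2, 0 °C to rt; volatiles removed in vacuo
Reagents that add atoms: acetyl chloride, CC(=O)Cl
Why: Acetal–acyl chloride exchange (the standard α-chloro ether synthesis), eased by the p-benzyloxy group that stabilises the intermediate oxocarbenium ion, and the new centre may be racemic because it becomes planar in the ylide.

Step 5
Reactants: 8 racemic α-chloro ether; 5 (5S)-5-[4-(benzyloxy)-3-methoxyphenyl]furan-2(5H)-one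
Product: 10 (3S,3aR,6S,6aS)-3,6-bis[4-(benzyloxy)-3-methoxyphenyl]tetrahydro-1H,3H-furo[3,4-c]furan-1-one (cis-fused, both aryl groups exo), via carbonyl ylide 9 (not isolated)
Conditions: CsF (dried, 3 equiv), MeCN, rt, slow addition of 8 (2 equiv) to 5
Reagents that add atoms: none
Why: Fluoride attacks the silicon of 8, which is in equilibrium with its oxocarbenium chloride, and 1,3-elimination of Me3SiF and chloride releases the non-stabilised carbonyl ylide 9, which adds as the 4π partner across the C3=C4 bond of 5 in a concerted but asynchronous [π4s+π2s] 1,3-dipolar cycloaddition. The closest known reaction types are the CsF-induced 1,3-elimination of α-chloroalkyl (trimethylsilyl)methyl ethers with capture of the ylide by acrylates, maleates and fumarates, and the anti-selective addition of silylmethylamine-derived azomethine ylides to 5-substituted butenolides. Oxolane ring A is closed by this intermolecular [3+2] cycloaddition, both C–C bonds (CH2 to C4 and ArCH to C3 of 5) forming on the same face of the ring-locked Z alkene, so the ring fusion can only be cis. C3a and C6a of 10 are set by approach of the ylide to the face of 5 anti to its C5 aryl group, and C6 is set by the E geometry of the ylide (inherited from the E oxocarbenium ion) combined with exo approach, in which the lactone ring points away from the ylide oxygen and the aryl group ends on the convex face, trans to the lactone carbonyl. Regioselectivity is secured by the p-benzyloxy group, which localises positive charge on the benzylic terminus and carbanion character (largest HOMO coefficient) on CH2, matching the β-carbon C4 (largest LUMO coefficient) of the lactone. The configurational integrity of 5, whose C5–H is acidic, is protected by keeping 8 in excess so that fluoride is consumed at silicon.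

Step 6
Reactants: 10 furofuranone cycloadduct
Product: 11 (S)-[4-(benzyloxy)-3-methoxyphenyl]{(3R,4R,5S)-5-[4-(benzyloxy)-3-methoxyphenyl]-4-(hydroxymethyl)oxolan-3-yl}methanol
Conditions: LiAlH4, THF, 0 °C; Na2SO4·10H2O
Reagents that add atoms: none
Why: Lactone-to-diol reduction by LiAlH4, which opens temporary ring B without touching the ethers or any of the four stereocentres.

Step 7
Reactants: 11 diol; 12 stearoyl chloride (octadecanoyl chloride)
Product: 13 bis(octadecanoate) of 11 (primary and benzylic hydroxyl both esterified)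
Conditions: 12 (2.5 equiv), Et3N, DMAP (cat.), CH2Cl2, 0 °C to rt; Et3N-deactivated SiO2
Reagents that add atoms: none
Why: DMAP-catalysed exhaustive O-acylation with an acid chloride, in which both hydroxyls are esterified so that no selectivity is required, the primary stearate being the ester of the target and the benzylic one a leaving group for the last step, with no stereocentre affected.

Step 8
Reactants: 13 bis(octadecanoate)
Product: 14 [(2S,3R,4R)-2-(4-hydroxy-3-methoxyphenyl)-4-(4-hydroxy-3-methoxybenzyl)oxolan-3-yl]methyl octadecanoate (target)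
Conditions: H2 (1 atm), Pd/C, EtOAc, rt, stopped once the benzylic ester is consumed
Reagents that add atoms: none
Why: Heterogeneous palladium-catalysed hydrogenolysis, in which the two aryl benzyl ethers and the acyclic p-oxygenated benzylic ester C–O bond should be cleaved well before the ring benzylic ether, the primary alkyl stearate is inert, the auxiliary benzylic stereocentre is erased and the three ring centres stay as set in step 5.

**Compound list**
1 | 4-(benzyloxy)-3-methoxybenzaldehyde | O=Cc1ccc(OCc2ccccc2)c(OC)c1 | starting material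
2 | methyl propiolate | C#CC(=O)OC | starting material
3 | methyl (R)-4-[4-(benzyloxy)-3-methoxyphenyl]-4-hydroxybut-2-ynoate | O[C@H](c1ccc(OCc2ccccc2)c(OC)c1)C#CC(=O)OC | intermediate
4 | methyl (2Z,4S)-4-[4-(benzyloxy)-3-methoxyphenyl]-4-hydroxybut-2-enoate (not isolated) | O[C@H](c1ccc(OCc2ccccc2)c(OC)c1)/C=C\C(=O)OC | intermediate
5 | (5S)-5-[4-(benzyloxy)-3-methoxyphenyl]furan-2(5H)-one | O=C1O[C@H](c2ccc(OCc3ccccc3)c(OC)c2)C=C1 | intermediate
6 | (trimethylsilyl)methanol | C[Si](C)(C)CO | starting material
7 | 1-(benzyloxy)-4-{bis[(trimethylsilyl)methoxy]methyl}-2-methoxybenzene | C[Si](C)(C)COC(OC[Si](C)(C)C)c1ccc(OCc2ccccc2)c(OC)c1 | intermediate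
8 | ({[4-(benzyloxy)-3-methoxyphenyl](chloro)methoxy}methyl)trimethylsilane, racemic | C[Si](C)(C)COC(Cl)c1ccc(OCc2ccccc2)c(OC)c1 | intermediate
9 | (E)-carbonyl ylide ArCH=O(+)–CH2(−) (not isolated) | [CH2-]/[O+]=C/c1ccc(OCc2ccccc2)c(OC)c1 | intermediate
10 | (3S,3aR,6S,6aS)-3,6-bis[4-(benzyloxy)-3-methoxyphenyl]tetrahydro-1H,3H-furo[3,4-c]furan-1-one | O=C1O[C@H](c2ccc(OCc3ccccc3)c(OC)c2)[C@H]2CO[C@H](c3ccc(OCc4ccccc4)c(OC)c3)[C@@H]12 | intermediate
11 | (S)-[4-(benzyloxy)-3-methoxyphenyl]{(3R,4R,5S)-5-[4-(benzyloxy)-3-methoxyphenyl]-4-(hydroxymethyl)oxolan-3-yl}methanol | OC[C@H]1[C@@H]([C@H](O)c2ccc(OCc3ccccc3)c(OC)c2)CO[C@@H]1c1ccc(OCc2ccccc2)c(OC)c1 | intermediate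
12 | stearoyl chloride | CCCCCCCCCCCCCCCCCC(=O)Cl | starting material
13 | bis(octadecanoate) of 11 | CCCCCCCCCCCCCCCCCC(=O)OC[C@H]1[C@@H]([C@H](OC(=O)CCCCCCCCCCCCCCCCC)c2ccc(OCc3ccccc3)c(OC)c2)CO[C@@H]1c1ccc(OCc2ccccc2)c(OC)c1 | intermediate
14 | [(2S,3R,4R)-2-(4-hydroxy-3-methoxyphenyl)-4-(4-hydroxy-3-methoxybenzyl)oxolan-3-yl]methyl octadecanoate | CCCCCCCCCCCCCCCCCC(=O)OC[C@H]1[C@@H](Cc2ccc(O)c(OC)c2)CO[C@@H]1c1ccc(O)c(OC)c1 | target

**Totals**
- Total step count: 8.
- Longest linear sequence: 6 steps (steps 1, 2, 5, 6, 7, 8). The branch through steps 3 and 4 is equally long.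

**Steps most likely to fail**

Step 5.
What may go wrong:
- Fluoride-induced deprotonation of the butenolide at C5, which would racemise it through the 2-oxyfuran anion.
- Collapse of the ylide to the epoxide, or its capture by adventitious aldehyde.
- Incomplete exo or regiochemical control.

The fallback sets out from 1 and 5 and comes back at 10. It makes the two bonds one after the other. Aldehyde 1 is reduced (NaBH4, MeOH) to 4-(benzyloxy)-3-methoxybenzyl alcohol F1. This is alkylated (NaH, Bu3SnCH2I, THF–DMF) to tributyl({[4-(benzyloxy)-3-methoxybenzyl]oxy}methyl)stannane F2. Tin–lithium exchange (n-BuLi, THF, −78 °C), formation of the homocuprate (CuBr·SMe2, 0.5 equiv) and conjugate addition to 5 anti to the aryl group should give the (4R,5S)-trans-4-[(arylmethoxy)methyl]-5-aryl lactone F3. Trifluoroacetylation (LiHMDS, CF3CO2CH2CF3, THF, −78 °C) gives the α-trifluoroacetyl lactone F4. Detrifluoroacetylative diazo transfer (MsN3, Et3N, MeCN) then gives the α-diazo lactone F5. Rh2(OAc)4 in CH2Cl2 closes ring A by 1,5 C–H insertion of the rhodium carbene into the benzylic ether C–H bond, and the fusion is necessarily cis. If the aryl group is delivered endo, as the (6R)-epimer of the furofuranone F6, it is equilibrated to 10 with camphorsulfonic acid in CH2Cl2. This works through reversible opening of the p-alkoxybenzylic ether. The same treatment would converge any such epimer formed in step 5.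

Step 8.
What may go wrong: over-hydrogenolysis, that is, cleavage of the ring C2–O benzylic bond once the phenols are free and before the benzylic ester is fully consumed.

The fallback sets out from 11 and comes back at 14. It separates the two reductive tasks. Diol 11 is acylated at the primary hydroxyl only (12, 1 equiv, 2,4,6-collidine, CH2Cl2, −20 °C) to the primary monostearate F7. The benzylic alcohol is converted with 1,1'-thiocarbonyldiimidazole (DMAP, CH2Cl2) into the O-(imidazol-1-ylthiocarbonyl) derivative F8. Barton–McCombie deoxygenation (Bu3SnH, AIBN, toluene, 80 °C) removes it to give the di-O-benzyl ether of the target F9. Only the two aryl benzyl ethers then remain. They are cleaved by catalytic transfer hydrogenolysis (1,4-cyclohexadiene, Pd/C, EtOH–EtOAc, rt), which should leave the cyclic benzylic ether intact.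

Step 1.
What may go wrong: insufficient facial discrimination or sluggish addition with the electron-rich aldehyde, and competing methyl transfer from zinc.

The fallback sets out from 1 and comes back at 5. Vinylmagnesium bromide (THF, 0 °C) adds to 1 to give racemic 1-[4-(benzyloxy)-3-methoxyphenyl]prop-2-en-1-ol F10. Lipase-catalysed kinetic resolution (Novozym 435, vinyl acetate, MTBE, rt) should convert the R enantiomer into the (R)-acetate F11 and leave the (S)-allylic alcohol F12, as the empirical size rule for secondary alcohols predicts. Acylation (acryloyl chloride, iPr2NEt, CH2Cl2, 0 °C) gives the (S)-acrylate F13. Ring-closing metathesis (second-generation Grubbs catalyst, CH2Cl2, reflux) then closes the butenolide 5 under neutral conditions.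

**Further compounds**
F1 | step 5 | 4-(benzyloxy)-3-methoxybenzyl alcohol | OCc1ccc(OCc2ccccc2)c(OC)c1
F2 | step 5 | tributyl({[4-(benzyloxy)-3-methoxybenzyl]oxy}methyl)stannane | CCCC[Sn](CCCC)(CCCC)COCc1ccc(OCc2ccccc2)c(OC)c1
F3 | step 5 | (4R,5S)-5-[4-(benzyloxy)-3-methoxyphenyl]-4-({[4-(benzyloxy)-3-methoxybenzyl]oxy}methyl)dihydrofuran-2(3H)-one | O=C1O[C@H](c2ccc(OCc3ccccc3)c(OC)c2)[C@@H](COCc2ccc(OCc3ccccc3)c(OC)c2)C1
F4 | step 5 | 3-(trifluoroacetyl) derivative of F3 | O=C1O[C@H](c2ccc(OCc3ccccc3)c(OC)c2)[C@@H](COCc2ccc(OCc3ccccc3)c(OC)c2)C1C(=O)C(F)(F)F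
F5 | step 5 | 3-diazo derivative of F3 | O=C1O[C@H](c2ccc(OCc3ccccc3)c(OC)c2)[C@@H](COCc2ccc(OCc3ccccc3)c(OC)c2)C1=[N+]=[N-]
F6 | step 5 | (3S,3aR,6R,6aS)-3,6-bis[4-(benzyloxy)-3-methoxyphenyl]tetrahydro-1H,3H-furo[3,4-c]furan-1-one (C6 epimer of 10) | O=C1O[C@H](c2ccc(OCc3ccccc3)c(OC)c2)[C@H]2CO[C@@H](c3ccc(OCc4ccccc4)c(OC)c3)[C@@H]12
F7 | step 8 | primary mono(octadecanoate) of 11 | CCCCCCCCCCCCCCCCCC(=O)OC[C@H]1[C@@H]([C@H](O)c2ccc(OCc3ccccc3)c(OC)c2)CO[C@@H]1c1ccc(OCc2ccccc2)c(OC)c1
F8 | step 8 | O-(imidazol-1-ylthiocarbonyl) derivative of F7 | CCCCCCCCCCCCCCCCCC(=O)OC[C@H]1[C@@H]([C@H](OC(=S)n2ccnc2)c2ccc(OCc3ccccc3)c(OC)c2)CO[C@@H]1c1ccc(OCc2ccccc2)c(OC)c1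
F9 | step 8 | di-O-benzyl ether of 14 | CCCCCCCCCCCCCCCCCC(=O)OC[C@H]1[C@@H](Cc2ccc(OCc3ccccc3)c(OC)c2)CO[C@@H]1c1ccc(OCc2ccccc2)c(OC)c1
F10 | step 1 | racemic 1-[4-(benzyloxy)-3-methoxyphenyl]prop-2-en-1-ol | C=CC(O)c1ccc(OCc2ccccc2)c(OC)c1
F11 | step 1 | (R)-1-[4-(benzyloxy)-3-methoxyphenyl]prop-2-en-1-yl acetate | CC(=O)O[C@@H](c1ccc(OCc2ccccc2)c(OC)c1)C=C
F12 | step 1 | (S)-1-[4-(benzyloxy)-3-methoxyphenyl]prop-2-en-1-ol | O[C@H](c1ccc(OCc2ccccc2)c(OC)c1)C=C
F13 | step 1 | (S)-1-[4-(benzyloxy)-3-methoxyphenyl]prop-2-en-1-yl acrylate | C=CC(=O)O[C@H](c1ccc(OCc2ccccc2)c(OC)c1)C=C
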